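## Retrosynthetic overview

- **Endgame:** the target comes from eightfold O-demethylation of its octamethyl ether. That ether comes from a Heck reaction of 4-methoxystyrene with the C6 bromide of the protected bis(dihydrobenzofuran). All six benzene rings are bought; only the two dihydrofuran rings are built.
- **Structural feature used:** in unit 2 (primed numbers) C2' carries only the catechol ring and lies between O1' and C3'. C3' is bonded to C3a', the ring B carbon next to oxygen-bearing C7a'. Cutting O1'–C2' and C2'–C3' therefore leaves an ortho-quinone methide of ring B (C7a'=O, C3a'=C3') and an arylcarbene equivalent. O1/C2/C3/C3a/C7a of unit 1 (ring A) repeat the pattern.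
- **Unit 2:** a racemic 2-[aryl(tosyl)methyl]phenol of ring B (salicylaldehyde, aryl Grignard reagent, p-toluenesulfinic acid) reacts with a C2-symmetric thiolanium 3,4-dimethoxybenzyl salt and base in a [4+1] annulation.
- **Link C3–C6' and unit 1:** the C6' bromide becomes an arylmagnesium that adds to the same salicylaldehyde. Sulfone formation follows, then a second [4+1] annulation with the mirror-image thiolanium 4-methoxybenzyl salt.
- **Ring order:** dihydrofuran of unit 2 first, then dihydrofuran of unit 1.

Key step: step 7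

Assumption: the sense of induction is carried over from the accepted model of benzylide transfer from 2,5-dimethylthiolane (bond formation on the open ylide face, then inversion at the ylide carbon), which pairs the (2S,5S)-thiolane with the (2S,3S) ring and the (2R,5R)-thiolane with the (2R,3R) ring; if the first experiment shows the opposite sense, the two thiolane enantiomers change places in the two salt-forming steps and nothing else changes.

## Route

Step 1
Reactants: 1 4-bromo-2,6-dimethoxybenzaldehyde
Product: 2 4-bromo-2-hydroxy-6-methoxybenzaldehyde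
Conditions: BCl3 (1.2 equiv), CH2Cl2, −78 °C to 0 °C; then H2O
Reagents that add atoms: none
Why: Chelation-directed Lewis acid ether cleavage, in which BCl3 bound to the aldehyde oxygen cleaves one ortho methyl ether and the resulting six-membered boron chelate no longer directs attack on the second one.

Step 2
Reactants: 3 1-bromo-3,5-dimethoxybenzene; 2 4-bromo-2-hydroxy-6-methoxybenzaldehyde
Product: 5 rac-5-bromo-2-[(3,5-dimethoxyphenyl)(hydroxy)methyl]-3-methoxyphenol, via 3,5-dimethoxyphenylmagnesium bromide 4 (not isolated)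
Conditions: 3 (2.5 equiv), Mg, cat. I2, THF, reflux; then 2 (1 equiv), THF, 0 °C to rt; aq NH4Cl
Reagents that add atoms: none
Why: Grignard addition in which the first equivalent of the cheap reagent deprotonates the phenol and the second adds to the aldehyde, the aryl bromide of 2 being inert to an arylmagnesium at this temperature and the new carbinol centre being racemic on purpose.

Step 3
Reactants: 5 rac-5-bromo-2-[(3,5-dimethoxyphenyl)(hydroxy)methyl]-3-methoxyphenol
Product: 6 rac-5-bromo-2-[(3,5-dimethoxyphenyl)(4-methylphenylsulfonyl)methyl]-3-methoxyphenol (racemic sulfone of ring B)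
Conditions: p-TolSO2H (1.5 equiv), CH2Cl2, rt
Reagents that add atoms: p-toluenesulfinic acid, Cc1ccc(cc1)S(=O)O
Why: Acid-promoted SN1 substitution, the standard preparation of 2-(tosylmethyl)phenols, in which the ortho-hydroxy/ortho-methoxy benzhydrol ionises easily and the soft sulfur of the sulfinate captures the cation to give the thermodynamically preferred sulfone.

Step 4
Reactants: 7 (2R,5R)-hexane-2,5-diol
Product: 8 (2R,5R)-hexane-2,5-diyl dimethanesulfonate
Conditions: MsCl (2.4 equiv), Et3N (3 equiv), CH2Cl2, 0 °C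
Reagents that add atoms: methanesulfonyl chloride, CS(=O)(=O)Cl
Why: O-sulfonylation at oxygen only, so both carbinol configurations are retained.

Step 5
Reactants: 8 (2R,5R)-hexane-2,5-diyl dimethanesulfonate
Product: 9 (2S,5S)-2,5-dimethylthiolane
Conditions: Na2S·9H2O (1.2 equiv), EtOH, rt; distillation
Reagents that add atoms: sodium sulfide, [Na+].[Na+].[S-2]
Why: Double SN2 displacement (the second is a 5-exo-tet closure) with inversion at both carbons, which turns the (R,R)-dimesylate into the trans (S,S)-thiolane.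

Step 6
Reactants: 9 (2S,5S)-2,5-dimethylthiolane; 10 3,4-dimethoxybenzyl chloride
Product: 11 (2S,5S)-1-(3,4-dimethoxybenzyl)-2,5-dimethylthiolanium tetrafluoroborate
Conditions: AgBF4 (1.05 equiv), CH2Cl2, 0 °C to rt, dark; precipitation with Et2O
Reagents that add atoms: silver tetrafluoroborate, [Ag+].F[B-](F)(F)F
Why: Silver-assisted S-alkylation of a sulfide, made irreversible by precipitation of AgCl and the non-nucleophilic counterion, with the twofold axis of 9 making both sulfur lone pairs equivalent so that a single salt forms.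

Step 7
Reactants: 6 racemic sulfone of ring B; 11 (2S,5S)-1-(3,4-dimethoxybenzyl)-2,5-dimethylthiolanium tetrafluoroborate
Product: 15 (2S,3S)-6-bromo-2-(3,4-dimethoxyphenyl)-3-(3,5-dimethoxyphenyl)-4-methoxy-2,3-dihydrobenzofuran (trans; 6'-bromo unit 2), via ortho-quinone methide 12 (not isolated), via sulfonium benzylide 13 (not isolated), via anti betaine 14 (not isolated)
Conditions: 11 (1.5 equiv), Cs2CO3 (3 equiv), 4 Å MS, MeCN/CH2Cl2 1:1, −20 °C to rt
Reagents that add atoms: none
Why: Proposed new method: Cs2CO3 deprotonates the phenol of 6, the phenoxide expels p-toluenesulfinate to give the planar ortho-quinone methide 12 (so the racemic centre disappears), and the same base reversibly converts 11 into benzylide 13, whose carbon adds to the exocyclic carbon of 12 (bond C2'–C3') with rearomatisation of ring B to the phenoxide of betaine 14, which then displaces the thiolane with inversion (bond O1'–C2'). The closest known reaction types are the carbonate-mediated, trans-selective [4+1] annulation of 2-(tosylmethyl)phenols with carbonyl-stabilised sulfonium ylides and the asymmetric epoxidation of aldehydes with the benzylide of this same thiolane; what is new is a chiral, non-stabilised benzylide acting on a quinone methide. The only ring closed, the dihydrofuran of unit 2, forms by 5-exo-tet substitution at C2'. C2' is controlled by the thiolane: its twofold axis allows one sulfonium salt only, the aryl group of 13 lies on the side of the sulfur lone pair away from the ring, the methyl group cis to the ylide carbon shields one face, and C–C bond formation on the open face followed by inversion should give 2'S. C3' is controlled by the relative topicity of the addition, the betaine that can close with the two aryl groups on opposite faces of the new ring being formed and consumed fastest, which gives trans and hence 3'S. The step needs one quinone methide geometry and attack at carbon only: the C4' methoxy group pushes the 3,5-dimethoxyphenyl group of 12 to the carbonyl side, the exocyclic carbon is the sole soft electrophilic site, aromatisation makes the addition irreversible, and the aryl bromide and methyl ethers are inert to carbonate.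

Step 8
Reactants: 16 (2S,5S)-hexane-2,5-diol
Product: 17 (2S,5S)-hexane-2,5-diyl dimethanesulfonate
Conditions: MsCl (2.4 equiv), Et3N (3 equiv), CH2Cl2, 0 °C
Reagents that add atoms: methanesulfonyl chloride, CS(=O)(=O)Cl
Why: O-sulfonylation with retention at both carbinol carbons, as in step 4.

Step 9
Reactants: 17 (2S,5S)-hexane-2,5-diyl dimethanesulfonate
Product: 18 (2R,5R)-2,5-dimethylthiolane
Conditions: Na2S·9H2O (1.2 equiv), EtOH, rt; distillation
Reagents that add atoms: sodium sulfide, [Na+].[Na+].[S-2]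
Why: Double SN2 displacement with inversion at both carbons, giving the mirror image of 9.

Step 10
Reactants: 18 (2R,5R)-2,5-dimethylthiolane; 19 4-methoxybenzyl chloride
Product: 20 (2R,5R)-1-(4-methoxybenzyl)-2,5-dimethylthiolanium tetrafluoroborate
Conditions: AgBF4 (1.05 equiv), CH2Cl2, 0 °C to rt, dark; precipitation with Et2O
Reagents that add atoms: silver tetrafluoroborate, [Ag+].F[B-](F)(F)F
Why: Silver-assisted S-alkylation as in step 6, again giving one salt because of the twofold axis.

Step 11
Reactants: 15 (2S,3S)-6-bromo-2-(3,4-dimethoxyphenyl)-3-(3,5-dimethoxyphenyl)-4-methoxy-2,3-dihydrobenzofuran; 2 4-bromo-2-hydroxy-6-methoxybenzaldehyde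
Product: 24 5-bromo-2-{[(2S,3S)-2-(3,4-dimethoxyphenyl)-3-(3,5-dimethoxyphenyl)-4-methoxy-2,3-dihydrobenzofuran-6-yl](hydroxy)methyl}-3-methoxyphenol (both carbinol epimers), via aryllithium 21 (not isolated), via arylmagnesium bromide 22 (not isolated), via sodium phenoxide 23 (not isolated)
Conditions: 15, n-BuLi (1.05 equiv), THF, −78 °C; MgBr2·OEt2 (1.2 equiv), −78 to −20 °C; separately 2 (1.5 equiv), NaH (1.5 equiv), THF, 0 °C; combine, −20 °C to rt; aq NH4Cl
Reagents that add atoms: none
Why: Bromine–lithium exchange outruns deprotonation at −78 °C, transmetalation to magnesium prevents halogen scrambling with the bromide of the aldehyde, prior deprotonation of 2 keeps the valuable aryl-metal from being quenched by the phenol, and the Grignard addition then forms C3–C6' with an unselective carbinol centre that step 13 erases.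

Step 12
Reactants: 24 the diol of step 11 (both carbinol epimers)
Product: 25 5-bromo-2-{[(2S,3S)-2-(3,4-dimethoxyphenyl)-3-(3,5-dimethoxyphenyl)-4-methoxy-2,3-dihydrobenzofuran-6-yl](4-methylphenylsulfonyl)methyl}-3-methoxyphenol (both sulfone epimers)
Conditions: p-TolSO2H (1.5 equiv), CH2Cl2, rt
Reagents that add atoms: p-toluenesulfinic acid, Cc1ccc(cc1)S(=O)O
Why: The same acid-promoted SN1 sulfinate substitution as in step 3, mild enough to leave the dihydrofuran ring of unit 2 closed.

Step 13
Reactants: 25 the sulfone of step 12 (both epimers); 20 (2R,5R)-1-(4-methoxybenzyl)-2,5-dimethylthiolanium tetrafluoroborate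
Product: 29 (2R,3R)-6-bromo-3-[(2S,3S)-2-(3,4-dimethoxyphenyl)-3-(3,5-dimethoxyphenyl)-4-methoxy-2,3-dihydrobenzofuran-6-yl]-4-methoxy-2-(4-methoxyphenyl)-2,3-dihydrobenzofuran, via ortho-quinone methide 26 (not isolated), via sulfonium benzylide 27 (not isolated), via anti betaine 28 (not isolated)
Conditions: 20 (1.5 equiv), Cs2CO3 (3 equiv), 4 Å MS, MeCN/CH2Cl2 1:1, −20 °C to rt
Reagents that add atoms: none
Why: Proposed new method: the mechanism is that of step 7 (sulfinate loss from the phenoxide of 25 gives planar 26 and erases the epimeric centre, benzylide 27 adds to the exocyclic carbon to form C2–C3, and the phenoxide of betaine 28 displaces the thiolane 5-exo-tet to form O1–C2), the closest known reaction types again being the carbonate-mediated [4+1] annulation of 2-(tosylmethyl)phenols with stabilised sulfonium ylides and benzylide epoxidation with this thiolane; the (2R,5R)-thiolane, mirror image of that in step 7, sets 2R through its open ylide face, the faster-closing betaine sets 3R (trans), and the stereocentres of unit 2 lie five bonds from the reacting carbon and should not disturb reagent control.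

Step 14
Reactants: 29 the bromide of step 13; 30 4-methoxystyrene
Product: 31 octamethyl ether of the target, (2R,3R)-3-[(2S,3S)-2-(3,4-dimethoxyphenyl)-3-(3,5-dimethoxyphenyl)-4-methoxy-2,3-dihydrobenzofuran-6-yl]-4-methoxy-2-(4-methoxyphenyl)-6-[(E)-2-(4-methoxyphenyl)ethenyl]-2,3-dihydrobenzofuran
Conditions: 30 (2 equiv), Pd(OAc)2 (5 mol %), P(o-tol)3 (15 mol %), Et3N (3 equiv), DMF, 110 °C
Reagents that add atoms: none
Why: Mizoroki–Heck reaction in which zerovalent palladium inserts into the only C–Br bond, the aryl group is delivered to the unsubstituted styrene terminus and syn β-hydride elimination gives the E-stilbene, while the four stereocentres are not acidic enough to be touched by Et3N.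

Step 15
Reactants: 31 octamethyl ether of the target
Product: 32 target, (2R,3R)-3-[(2S,3S)-2-(3,4-dihydroxyphenyl)-3-(3,5-dihydroxyphenyl)-4-hydroxy-2,3-dihydrobenzofuran-6-yl]-2-(4-hydroxyphenyl)-6-[(E)-2-(4-hydroxyphenyl)ethenyl]-2,3-dihydrobenzofuran-4-ol
Conditions: BBr3 (20 equiv), CH2Cl2, −78 °C to rt, dark; then ice/H2O
Reagents that add atoms: none
Why: Lewis acid cleavage of all eight aryl methyl ethers with BBr3, in which any reversible opening of the benzylic C2–O1 or C2'–O1' bond should reclose to the more stable trans ring while C3 and C3' stay untouched, so that the configuration is kept.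

## Compound list

1 | 4-bromo-2,6-dimethoxybenzaldehyde | COc1cc(Br)cc(OC)c1C=O | starting material
2 | 4-bromo-2-hydroxy-6-methoxybenzaldehyde | COc1cc(Br)cc(O)c1C=O | intermediate
3 | 1-bromo-3,5-dimethoxybenzene | COc1cc(Br)cc(OC)c1 | starting material
4 | 3,5-dimethoxyphenylmagnesium bromide (formed in the flask) | COc1cc([Mg]Br)cc(OC)c1 | intermediate
5 | rac-5-bromo-2-[(3,5-dimethoxyphenyl)(hydroxy)methyl]-3-methoxyphenol | COc1cc(Br)cc(O)c1C(O)c1cc(OC)cc(OC)c1 | intermediate
6 | rac-5-bromo-2-[(3,5-dimethoxyphenyl)(4-methylphenylsulfonyl)methyl]-3-methoxyphenol | COc1cc(Br)cc(O)c1C(c1cc(OC)cc(OC)c1)S(=O)(=O)c1ccc(C)cc1 | intermediate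
7 | (2R,5R)-hexane-2,5-diol | C[C@@H](O)CC[C@@H](C)O | starting material
8 | (2R,5R)-hexane-2,5-diyl dimethanesulfonate | C[C@@H](OS(C)(=O)=O)CC[C@@H](C)OS(C)(=O)=O | intermediate
9 | (2S,5S)-2,5-dimethylthiolane | C[C@H]1CC[C@H](C)S1 | intermediate
10 | 3,4-dimethoxybenzyl chloride | COc1ccc(CCl)cc1OC | starting material
11 | (2S,5S)-1-(3,4-dimethoxybenzyl)-2,5-dimethylthiolanium tetrafluoroborate | C[C@H]1CC[C@H](C)[S+]1Cc1ccc(OC)c(OC)c1.F[B-](F)(F)F | intermediate
12 | (6Z)-3-bromo-6-(3,5-dimethoxybenzylidene)-5-methoxycyclohexa-2,4-dien-1-one, ortho-quinone methide of ring B, aryl group expected on the carbonyl side (formed in the flask) | O=C1C=C(Br)C=C(OC)/C1=C/c1cc(OC)cc(OC)c1 | intermediate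
13 | (2S,5S)-2,5-dimethylthiolanium 3,4-dimethoxybenzylide (formed in the flask) | C[C@H]1CC[C@H](C)[S+]1[CH-]c1ccc(OC)c(OC)c1 | intermediate
14 | anti betaine: ring B phenoxide with C3' (S) bearing the 3,5-dimethoxyphenyl group and C2' (R) bearing the 3,4-dimethoxyphenyl group and the (2S,5S)-thiolanium (formed in the flask) | [O-]c1cc(Br)cc(OC)c1[C@H](c1cc(OC)cc(OC)c1)[C@H](c1ccc(OC)c(OC)c1)[S+]1[C@@H](C)CC[C@@H]1C | intermediate
15 | (2S,3S)-6-bromo-2-(3,4-dimethoxyphenyl)-3-(3,5-dimethoxyphenyl)-4-methoxy-2,3-dihydrobenzofuran | Brc1cc(OC)c2c(c1)O[C@H](c1ccc(OC)c(OC)c1)[C@H]2c1cc(OC)cc(OC)c1 | intermediate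
16 | (2S,5S)-hexane-2,5-diol | C[C@H](O)CC[C@H](C)O | starting material
17 | (2S,5S)-hexane-2,5-diyl dimethanesulfonate | C[C@H](OS(C)(=O)=O)CC[C@H](C)OS(C)(=O)=O | intermediate
18 | (2R,5R)-2,5-dimethylthiolane | C[C@@H]1CC[C@@H](C)S1 | intermediate
19 | 4-methoxybenzyl chloride | COc1ccc(CCl)cc1 | starting material
20 | (2R,5R)-1-(4-methoxybenzyl)-2,5-dimethylthiolanium tetrafluoroborate | C[C@@H]1CC[C@@H](C)[S+]1Cc1ccc(OC)cc1.F[B-](F)(F)F | intermediate
21 | 6-lithio derivative of 15 (formed in the flask) | [Li]c1cc(OC)c2c(c1)O[C@H](c1ccc(OC)c(OC)c1)[C@H]2c1cc(OC)cc(OC)c1 | intermediate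
22 | 6-(bromomagnesio) derivative of 15 (formed in the flask) | Br[Mg]c1cc(OC)c2c(c1)O[C@H](c1ccc(OC)c(OC)c1)[C@H]2c1cc(OC)cc(OC)c1 | intermediate
23 | sodium 5-bromo-2-formyl-3-methoxyphenolate (formed in the flask) | [Na+].[O-]c1cc(Br)cc(OC)c1C=O | intermediate
24 | 5-bromo-2-{[(2S,3S)-2-(3,4-dimethoxyphenyl)-3-(3,5-dimethoxyphenyl)-4-methoxy-2,3-dihydrobenzofuran-6-yl](hydroxy)methyl}-3-methoxyphenol, both carbinol epimers | COc1cc(Br)cc(O)c1C(O)c1cc(OC)c2c(c1)O[C@H](c1ccc(OC)c(OC)c1)[C@H]2c1cc(OC)cc(OC)c1 | intermediate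
25 | 5-bromo-2-{[(2S,3S)-2-(3,4-dimethoxyphenyl)-3-(3,5-dimethoxyphenyl)-4-methoxy-2,3-dihydrobenzofuran-6-yl](4-methylphenylsulfonyl)methyl}-3-methoxyphenol, both sulfone epimers | COc1cc(Br)cc(O)c1C(c1cc(OC)c2c(c1)O[C@H](c1ccc(OC)c(OC)c1)[C@H]2c1cc(OC)cc(OC)c1)S(=O)(=O)c1ccc(C)cc1 | intermediate
26 | ortho-quinone methide of ring A, (6Z)-3-bromo-5-methoxycyclohexa-2,4-dien-1-one carrying at C6 the methylidene group substituted by the 6-yl residue of unit 2 (formed in the flask) | O=C1C=C(Br)C=C(OC)/C1=C/c1cc(OC)c2c(c1)O[C@H](c1ccc(OC)c(OC)c1)[C@H]2c1cc(OC)cc(OC)c1 | intermediate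
27 | (2R,5R)-2,5-dimethylthiolanium 4-methoxybenzylide (formed in the flask) | C[C@@H]1CC[C@@H](C)[S+]1[CH-]c1ccc(OC)cc1 | intermediate
28 | anti betaine: ring A phenoxide with C3 (R) bearing unit 2 and C2 (S) bearing the 4-methoxyphenyl group and the (2R,5R)-thiolanium (formed in the flask) | [O-]c1cc(Br)cc(OC)c1[C@@H](c1cc(OC)c2c(c1)O[C@H](c1ccc(OC)c(OC)c1)[C@H]2c1cc(OC)cc(OC)c1)[C@@H](c1ccc(OC)cc1)[S+]1[C@H](C)CC[C@H]1C | intermediate
29 | (2R,3R)-6-bromo-3-[(2S,3S)-2-(3,4-dimethoxyphenyl)-3-(3,5-dimethoxyphenyl)-4-methoxy-2,3-dihydrobenzofuran-6-yl]-4-methoxy-2-(4-methoxyphenyl)-2,3-dihydrobenzofuran | Brc1cc(OC)c2c(c1)O[C@@H](c1ccc(OC)cc1)[C@@H]2c1cc(OC)c2c(c1)O[C@H](c1ccc(OC)c(OC)c1)[C@H]2c1cc(OC)cc(OC)c1 | intermediate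
30 | 4-methoxystyrene | C=Cc1ccc(OC)cc1 | starting material
31 | octamethyl ether of the target | COc1ccc(/C=C/c2cc(OC)c3c(c2)O[C@@H](c2ccc(OC)cc2)[C@@H]3c2cc(OC)c3c(c2)O[C@H](c2ccc(OC)c(OC)c2)[C@H]3c2cc(OC)cc(OC)c2)cc1 | intermediate
32 | CNP0107857.3, (2R,3R,2'S,3'S) | Oc1ccc(/C=C/c2cc(O)c3c(c2)O[C@@H](c2ccc(O)cc2)[C@@H]3c2cc(O)c3c(c2)O[C@H](c2ccc(O)c(O)c2)[C@H]3c2cc(O)cc(O)c2)cc1 | target

## Step count and risks

Total step count: 15.
Longest linear sequence: 9 steps (1, 2, 3, 7, 11, 12, 13, 14, 15).

### Step 7

**What may go wrong:**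
- Deprotonation of the electron-rich salt may be slow.
- The benzyl group of the salt may transfer to sulfinate or phenoxide.
- The betaine may ionise at the dimethoxybenzylic carbon before ring closure. That would hand stereocontrol to C3' alone and lower the enantiopurity.
- The ylide faces may be poorly discriminated.

**Fallback:** it uses known chemistry, namely enantioselective intramolecular C–H insertion of a donor/donor rhodium carbene followed by acid equilibration. It sets out from 5 and returns at 15.

The phenol of 5 is alkylated with 10 (K2CO3, DMF, rt) to the benzyl ether carbinol F1. MnO2 in CH2Cl2 oxidises this to the benzophenone F2. Hydrazine hydrate (EtOH, cat. AcOH, reflux) gives the hydrazone F3. MnO2 converts it into the diaryldiazomethane F4, which is treated without isolation with Rh2(R-PTAD)4 or its enantiomer (1 mol %, CH2Cl2, 0 °C), whichever delivers 3'S. The carbene inserts into the activated benzylic ether C–H bond in preference to the methoxy C–H bonds and should give the cis-(2R,3S)-dihydrobenzofuran F5. TFA in CH2Cl2 then equilibrates C2' through the dimethoxybenzylic cation to the trans compound 15, and C3' is not touched.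

### Step 13

**What may go wrong:**
- The processes listed for step 7 apply again.
- The 4-methoxybenzyl salt is even less acidic.
- The quinone methide is bulkier.
- The ylide face selection may be eroded. Because unit 2 is already set, such stereochemical errors appear as diastereomers and lower the throughput.

**Fallback:** it applies the same known carbene chemistry under catalyst control. It sets out from 24 and returns at 29.

The phenol of 24 is alkylated with 19 (K2CO3, DMF) to the 4-methoxybenzyl ether carbinol F6. MnO2 gives the diaryl ketone F7. Hydrazine hydrate gives the hydrazone F8. MnO2 gives the diaryldiazomethane F9. The Rh2(PTAD)4 enantiomer opposite to that of the first fallback effects C–H insertion to the unit 1 cis-(2S,3R) compound F10. TFA in CH2Cl2 equilibrates C2 to the trans compound 29, and the trans ring of unit 2 returns to itself under the same conditions.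

### Step 15

**What may go wrong:**
- The electron-rich stilbene may be protonated or oligomerised by the large excess of Lewis acid.
- A dihydrofuran C–O bond may open irreversibly.
- Ether cleavage may be incomplete.
- The polyphenol may be oxidised on work-up.

**Fallback:** the stilbene is never exposed to BBr3. It sets out from 29 and returns at 32.

BBr3 (CH2Cl2, −78 °C to rt) converts 29 into the heptaphenol bromide F11. Ac2O/pyridine gives the heptaacetate bromide F12. A Heck reaction with commercial 4-acetoxystyrene (Pd(OAc)2, P(o-tol)3, Et3N, DMF, 100 °C) gives the octaacetate stilbene F13. Mild methanolysis (cat. K2CO3, MeOH, 0 °C, under argon) releases 32.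

## Further compounds

F1 | step 7 | rac-[4-bromo-2-(3,4-dimethoxybenzyloxy)-6-methoxyphenyl](3,5-dimethoxyphenyl)methanol | COc1cc(Br)cc(OCc2ccc(OC)c(OC)c2)c1C(O)c1cc(OC)cc(OC)c1
F2 | step 7 | [4-bromo-2-(3,4-dimethoxybenzyloxy)-6-methoxyphenyl](3,5-dimethoxyphenyl)methanone | COc1cc(Br)cc(OCc2ccc(OC)c(OC)c2)c1C(=O)c1cc(OC)cc(OC)c1
F3 | step 7 | hydrazone of F2 | COc1cc(Br)cc(OCc2ccc(OC)c(OC)c2)c1C(=NN)c1cc(OC)cc(OC)c1
F4 | step 7 | diaryldiazomethane from F3 | COc1cc(Br)cc(OCc2ccc(OC)c(OC)c2)c1C(=[N+]=[N-])c1cc(OC)cc(OC)c1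
F5 | step 7 | cis-(2R,3S)-6-bromo-2-(3,4-dimethoxyphenyl)-3-(3,5-dimethoxyphenyl)-4-methoxy-2,3-dihydrobenzofuran | Brc1cc(OC)c2c(c1)O[C@@H](c1ccc(OC)c(OC)c1)[C@H]2c1cc(OC)cc(OC)c1
F6 | step 13 | O-(4-methoxybenzyl) ether of 24, both carbinol epimers | COc1cc(Br)cc(OCc2ccc(OC)cc2)c1C(O)c1cc(OC)c2c(c1)O[C@H](c1ccc(OC)c(OC)c1)[C@H]2c1cc(OC)cc(OC)c1
F7 | step 13 | diaryl ketone from F6 | COc1cc(Br)cc(OCc2ccc(OC)cc2)c1C(=O)c1cc(OC)c2c(c1)O[C@H](c1ccc(OC)c(OC)c1)[C@H]2c1cc(OC)cc(OC)c1
F8 | step 13 | hydrazone of F7 | COc1cc(Br)cc(OCc2ccc(OC)cc2)c1C(=NN)c1cc(OC)c2c(c1)O[C@H](c1ccc(OC)c(OC)c1)[C@H]2c1cc(OC)cc(OC)c1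
F9 | step 13 | diaryldiazomethane from F8 | COc1cc(Br)cc(OCc2ccc(OC)cc2)c1C(=[N+]=[N-])c1cc(OC)c2c(c1)O[C@H](c1ccc(OC)c(OC)c1)[C@H]2c1cc(OC)cc(OC)c1
F10 | step 13 | C2 epimer of 29, unit 1 cis-(2S,3R), unit 2 (2S,3S) | Brc1cc(OC)c2c(c1)O[C@H](c1ccc(OC)cc1)[C@@H]2c1cc(OC)c2c(c1)O[C@H](c1ccc(OC)c(OC)c1)[C@H]2c1cc(OC)cc(OC)c1
F11 | step 15 | heptaphenol bromide (29 with all seven methyl ethers cleaved) | Brc1cc(O)c2c(c1)O[C@@H](c1ccc(O)cc1)[C@@H]2c1cc(O)c2c(c1)O[C@H](c1ccc(O)c(O)c1)[C@H]2c1cc(O)cc(O)c1
F12 | step 15 | heptaacetate of F11 | Brc1cc(OC(C)=O)c2c(c1)O[C@@H](c1ccc(OC(C)=O)cc1)[C@@H]2c1cc(OC(C)=O)c2c(c1)O[C@H](c1ccc(OC(C)=O)c(OC(C)=O)c1)[C@H]2c1cc(OC(C)=O)cc(OC(C)=O)c1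
F13 | step 15 | octaacetate of the target | CC(=O)Oc1ccc(/C=C/c2cc(OC(C)=O)c3c(c2)O[C@@H](c2ccc(OC(C)=O)cc2)[C@@H]3c2cc(OC(C)=O)c3c(c2)O[C@H](c2ccc(OC(C)=O)c(OC(C)=O)c2)[C@H]3c2cc(OC(C)=O)cc(OC(C)=O)c2)cc1
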